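**Strategy.** Ring A of the chromene (C4a, C5, C6, C7, C8, C8a) carries oxygen at C5, C8 and C8a and the aroylcarbonyl group at C6. It is therefore opened at C6–C7 into a chain in which C6 is the methylene of a 1,3-diketone and C7 is an aldehyde held as its dimethyl acetal. Both arms sit cis on the C4a=C8a enol-ether double bond of a preformed dihydropyran (ring B). One acid treatment should join C6 to C7, expel two molecules of methanol and deliver the aromatic ring with the 5-hydroxy and 8-methoxy groups in place, while the second benzil carbonyl stays ketalised. Hydrolysis and dehydrogenation of C3–C4 finish the synthesis.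

Key step: step 9

Remarks on the chemistry:
- Chroman numbering (O1, C2, C3, C4, C4a, C5 to C8, C8a) is used for these atoms in all intermediates.
- 2,2-Dimethoxyacetaldehyde is assumed to be used anhydrous (commercial solution in tert-butyl methyl ether, or dried from the aqueous solution).
- The target is achiral. The stereocentres in 6, 7, 8, 9 and 16 to 20 are not controlled and all disappear in step 9.

Step 1
Reactants: 1 acrolein; 2 isobutene
Product: 3 2,2-dimethyl-3,4-dihydro-2H-pyran
Conditions: excess 2, hydroquinone (cat.), neat, autoclave, 200 °C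
Reagents that add atoms: none
Why: Thermal hetero-Diels–Alder reaction with inverse electron demand, acrolein acting as the 1-oxadiene; the oxygen should bond to the more substituted alkene carbon and give the 2,2-dimethyl regioisomer, with no stereocentre formed.

Step 2
Reactants: 3 2,2-dimethyl-3,4-dihydro-2H-pyran; 4 2,2-dimethoxyacetaldehyde
Product: 7 racemic 2,2-dimethyl-6-(1,2,2-trimethoxyethyl)-3,4-dihydro-2H-pyran, via vinyllithium 5 (not isolated), via lithium alkoxide 6 (not isolated)
Conditions: t-BuLi, THF–pentane, −78 → 0 °C; 4, −78 °C; MeI, DMPU, −78 °C → rt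
Reagents that add atoms: iodomethane, CI
Why: α-Lithiation of the cyclic enol ether at the vinylic carbon next to oxygen, 1,2-addition to the aldehyde and Williamson O-methylation of the alkoxide in the same flask, so the acid-sensitive carbinol is never handled; the new stereocentre (C8) forms without control and is erased in step 9.

Step 3
Reactants: 7 racemic 2,2-dimethyl-6-(1,2,2-trimethoxyethyl)-3,4-dihydro-2H-pyran
Product: 9 racemic 2,2-dimethyl-6-(1,2,2-trimethoxyethyl)-3,4-dihydro-2H-pyran-5-carbaldehyde, via iminium salt 8 (not isolated)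
Conditions: POCl3, DMF, 0 °C → rt; then aq. NaOAc, 0 °C
Reagents that add atoms: N,N-dimethylformamide, CN(C)C=O (formyl carbon); water, O (carbonyl oxygen)
Why: Vilsmeier–Haack formylation at the nucleophilic β-carbon of the enol ether (C4a), after which proton loss from the acylated carbon restores the conjugated β-alkoxy enal; the low temperature and buffered quench should spare the α-methoxy acetal, which ionises reluctantly.

Step 4
Reactants: 10 methyl 2-(4-methoxyphenyl)-2-oxoacetate
Product: 11 methyl 2,2-dimethoxy-2-(4-methoxyphenyl)acetate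
Conditions: HC(OMe)3, MeOH, H2SO4 (cat.), reflux
Reagents that add atoms: trimethyl orthoformate, COC(OC)OC; methanol, CO
Why: Acid-catalysed ketalisation of the activated ketone of an α-keto ester, driven to completion by the orthoformate as water scavenger; the ester is unchanged.

Step 5
Reactants: 11 methyl 2,2-dimethoxy-2-(4-methoxyphenyl)acetate
Product: 12 N,2,2-trimethoxy-2-(4-methoxyphenyl)-N-methylacetamide
Conditions: MeNH(OMe)·HCl, i-PrMgCl, THF, −20 → 0 °C
Reagents that add atoms: N,O-dimethylhydroxylamine hydrochloride, CNOC.Cl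
Why: Aminolysis of the ester by the magnesium amide of N,O-dimethylhydroxylamine gives the Weinreb amide under purely basic conditions, which the ketal tolerates.

Step 6
Reactants: 12 N,2,2-trimethoxy-2-(4-methoxyphenyl)-N-methylacetamide
Product: 14 1,1-dimethoxy-1-(4-methoxyphenyl)propan-2-one, via magnesium chelate 13 (not isolated)
Conditions: MeMgBr, THF, 0 °C; aq. NH4Cl
Reagents that add atoms: methylmagnesium bromide, C[Mg]Br
Why: Weinreb ketone synthesis, in which the chelated tetrahedral adduct survives until work-up so that the Grignard reagent adds only once.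

Step 7
Reactants: 14 1,1-dimethoxy-1-(4-methoxyphenyl)propan-2-one; 9 racemic 2,2-dimethyl-6-(1,2,2-trimethoxyethyl)-3,4-dihydro-2H-pyran-5-carbaldehyde
Product: 17 4-[2,2-dimethyl-6-(1,2,2-trimethoxyethyl)-3,4-dihydro-2H-pyran-5-yl]-4-hydroxy-1,1-dimethoxy-1-(4-methoxyphenyl)butan-2-one (mixture of racemic diastereomers), via lithium enolate 15 (not isolated), via lithium aldolate 16 (not isolated)
Conditions: LiN(SiMe3)2, THF, −78 °C; then 9, −78 °C; aq. NH4Cl, −78 °C
Reagents that add atoms: none
Why: Directed crossed aldol addition, in which the ketone (enolisable only at its methyl group) is converted fully into its lithium enolate before the aldehyde, which has no α-hydrogen, is added; the cold neutral quench should prevent β-elimination, and the uncontrolled carbinol stereocentre is removed in step 8.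

Step 8
Reactants: 17 4-[2,2-dimethyl-6-(1,2,2-trimethoxyethyl)-3,4-dihydro-2H-pyran-5-yl]-4-hydroxy-1,1-dimethoxy-1-(4-methoxyphenyl)butan-2-one
Product: 18 racemic 1-[2,2-dimethyl-6-(1,2,2-trimethoxyethyl)-3,4-dihydro-2H-pyran-5-yl]-4,4-dimethoxy-4-(4-methoxyphenyl)butane-1,3-dione
Conditions: Dess–Martin periodinane, pyridine, CH2Cl2, 0 °C → rt
Reagents that add atoms: none
Why: Dess–Martin oxidation of a β-hydroxy ketone to the 1,3-diketone under pyridine buffering, conditions that leave the enol ether, the acetal and the ketal untouched.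

Step 9
Reactants: 18 racemic 1-[2,2-dimethyl-6-(1,2,2-trimethoxyethyl)-3,4-dihydro-2H-pyran-5-yl]-4,4-dimethoxy-4-(4-methoxyphenyl)butane-1,3-dione
Product: 21 1-(5-hydroxy-8-methoxy-2,2-dimethylchroman-6-yl)-2,2-dimethoxy-2-(4-methoxyphenyl)ethanone, via cyclised adduct 19 (not isolated), via dienone 20 (not isolated)
Conditions: CSA (0.3 equiv, anhydrous), ClCH2CH2Cl, 60 °C, sealed vessel
Reagents that add atoms: none
Why: Acid ionises the C7 dimethyl acetal to an oxocarbenium ion that the enol of the 1,3-diketone captures at C6 (adduct 19), β-elimination of methanol across C6–C7 gives the cross-conjugated dienone 20, and loss of its doubly allylic C8 proton gives the aromatic tautomer, so the C8 methoxy group is kept and C5 emerges as the chelated phenol. The closest known reaction type is the acid-mediated Knoevenagel or Mukaiyama-type condensation of a β-dicarbonyl compound with an acetal followed by aromatisation, as in aldol cyclisations of poly-β-carbonyl chains to acylphenols. Ring A closes in a 6-(enolendo)-exo-trig mode, with the C5=C6 enol inside the new ring and the C7=O+ bond outside it. No stereocentre remains, because the transient ones at C6 and C7 and the racemic one at C8 all become sp2 carbons. The step needs chemoselectivity among nucleophilic carbons and among ionisable acetals: C6 is the only enol carbon held six atoms from C7 by the rigid cis C4a=C8a bond, while the benzylic ketal is slowed by its adjacent carbonyl group and, in the closed anhydrous system, should only return to itself by recapture of the released methanol. Capture of the oxocarbenium ion by the C5 oxygen is reversible, whereas the carbon closure is drained irreversibly by aromatisation.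

Step 10
Reactants: 21 1-(5-hydroxy-8-methoxy-2,2-dimethylchroman-6-yl)-2,2-dimethoxy-2-(4-methoxyphenyl)ethanone
Product: 22 1-(5-hydroxy-8-methoxy-2,2-dimethylchroman-6-yl)-2-(4-methoxyphenyl)ethane-1,2-dione
Conditions: 2 M aq. HCl, THF, 50 °C
Reagents that add atoms: water, O
Why: Acid-catalysed hydrolysis of the α-keto dimethyl ketal to the benzil, which the aryl methyl ethers, the phenol and the saturated chroman ring should withstand; the open diketone is favoured by the hydrogen bond from the 5-hydroxy group to the C6 carbonyl.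

Step 11
Reactants: 22 1-(5-hydroxy-8-methoxy-2,2-dimethylchroman-6-yl)-2-(4-methoxyphenyl)ethane-1,2-dione
Product: 23 Dielsianone, 1-(5-hydroxy-8-methoxy-2,2-dimethyl-2H-chromen-6-yl)-2-(4-methoxyphenyl)ethane-1,2-dione
Conditions: DDQ, dry benzene, reflux
Reagents that add atoms: none
Why: DDQ dehydrogenation of a 2,2-dimethylchroman, by hydride abstraction from benzylic C4 (cation stabilised by O1 and the 5-oxygen) and loss of a C3 proton to give the chromene; the dry medium and the deactivating acyl group should protect the hydroquinone monomethyl ether ring.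

**Compound list**

1 | acrolein | C=CC=O | starting material
2 | isobutene | CC(C)=C | starting material
3 | 2,2-dimethyl-3,4-dihydro-2H-pyran | CC1(C)CCC=CO1 | intermediate
4 | 2,2-dimethoxyacetaldehyde | COC(OC)C=O | starting material
5 | 6-lithio-2,2-dimethyl-3,4-dihydro-2H-pyran | [Li]C1=CCCC(C)(C)O1 | intermediate
6 | lithium 1-(6,6-dimethyl-5,6-dihydro-4H-pyran-2-yl)-2,2-dimethoxyethanolate (racemic) | [Li]OC(C(OC)OC)C1=CCCC(C)(C)O1 | intermediate
7 | 2,2-dimethyl-6-(1,2,2-trimethoxyethyl)-3,4-dihydro-2H-pyran (racemic) | COC(OC)C(OC)C1=CCCC(C)(C)O1 | intermediate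
8 | N-{[2,2-dimethyl-6-(1,2,2-trimethoxyethyl)-3,4-dihydro-2H-pyran-5-yl]methylidene}-N-methylmethanaminium chloride (racemic) | COC(OC)C(OC)C1=C(C=[N+](C)C)CCC(C)(C)O1.[Cl-] | intermediate
9 | 2,2-dimethyl-6-(1,2,2-trimethoxyethyl)-3,4-dihydro-2H-pyran-5-carbaldehyde (racemic) | COC(OC)C(OC)C1=C(C=O)CCC(C)(C)O1 | intermediate
10 | methyl 2-(4-methoxyphenyl)-2-oxoacetate | COC(=O)C(=O)c1ccc(OC)cc1 | starting material
11 | methyl 2,2-dimethoxy-2-(4-methoxyphenyl)acetate | COC(=O)C(OC)(OC)c1ccc(OC)cc1 | intermediate
12 | N,2,2-trimethoxy-2-(4-methoxyphenyl)-N-methylacetamide | CON(C)C(=O)C(OC)(OC)c1ccc(OC)cc1 | intermediate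
13 | bromomagnesium alkoxide of the tetrahedral adduct of 12 with MeMgBr (racemic) | CON(C)C(C)(O[Mg]Br)C(OC)(OC)c1ccc(OC)cc1 | intermediate
14 | 1,1-dimethoxy-1-(4-methoxyphenyl)propan-2-one | CC(=O)C(OC)(OC)c1ccc(OC)cc1 | intermediate
15 | lithium 3,3-dimethoxy-3-(4-methoxyphenyl)prop-1-en-2-olate | [Li]OC(=C)C(OC)(OC)c1ccc(OC)cc1 | intermediate
16 | lithium alkoxide of 17 (diastereomer mixture) | COC(OC)C(OC)C1=C(C(O[Li])CC(=O)C(OC)(OC)c2ccc(OC)cc2)CCC(C)(C)O1 | intermediate
17 | 4-[2,2-dimethyl-6-(1,2,2-trimethoxyethyl)-3,4-dihydro-2H-pyran-5-yl]-4-hydroxy-1,1-dimethoxy-1-(4-methoxyphenyl)butan-2-one (mixture of racemic diastereomers) | COC(OC)C(OC)C1=C(C(O)CC(=O)C(OC)(OC)c2ccc(OC)cc2)CCC(C)(C)O1 | intermediate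
18 | 1-[2,2-dimethyl-6-(1,2,2-trimethoxyethyl)-3,4-dihydro-2H-pyran-5-yl]-4,4-dimethoxy-4-(4-methoxyphenyl)butane-1,3-dione (racemic) | COC(OC)C(OC)C1=C(C(=O)CC(=O)C(OC)(OC)c2ccc(OC)cc2)CCC(C)(C)O1 | intermediate
19 | 6-[2,2-dimethoxy-2-(4-methoxyphenyl)acetyl]-7,8-dimethoxy-2,2-dimethyl-2,3,4,6,7,8-hexahydro-5H-chromen-5-one (diastereomer mixture) | COc1ccc(C(OC)(OC)C(=O)C2C(OC)C(OC)C3=C(CCC(C)(C)O3)C2=O)cc1 | intermediate
20 | 6-[2,2-dimethoxy-2-(4-methoxyphenyl)acetyl]-8-methoxy-2,2-dimethyl-2,3,4,8-tetrahydro-5H-chromen-5-one (racemic) | COc1ccc(C(OC)(OC)C(=O)C2=CC(OC)C3=C(CCC(C)(C)O3)C2=O)cc1 | intermediate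
21 | 1-(5-hydroxy-8-methoxy-2,2-dimethylchroman-6-yl)-2,2-dimethoxy-2-(4-methoxyphenyl)ethanone | COc1ccc(C(OC)(OC)C(=O)c2cc(OC)c3c(c2O)CCC(C)(C)O3)cc1 | intermediate
22 | 1-(5-hydroxy-8-methoxy-2,2-dimethylchroman-6-yl)-2-(4-methoxyphenyl)ethane-1,2-dione | COc1ccc(C(=O)C(=O)c2cc(OC)c3c(c2O)CCC(C)(C)O3)cc1 | intermediate
23 | Dielsianone, 1-(5-hydroxy-8-methoxy-2,2-dimethyl-2H-chromen-6-yl)-2-(4-methoxyphenyl)ethane-1,2-dione | COc1ccc(C(=O)C(=O)c2cc(OC)c3c(c2O)C=CC(C)(C)O3)cc1 | target

**Step count.** Total: 11 steps. Longest linear sequence: 8 steps (1, 2, 3, 7, 8, 9, 10, 11; the aryl branch 4, 5, 6, 7 to 11 is equally long).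

**Steps most likely to fail**

1. Step 9. The α-methoxy acetal may ionise too slowly, so that the benzylic ketal ionises first and is captured by the C5 oxygen, or the vinylogous ester may degrade on prolonged heating with acid. The fallback sets out from 18 and changes the electrophile from an oxocarbenium ion to a free aldehyde. Aqueous trifluoroacetic acid in CH2Cl2 at rt hydrolyses both the C7 acetal and the benzylic ketal to the keto aldehyde 1-[6-(1-methoxy-2-oxoethyl)-2,2-dimethyl-3,4-dihydro-2H-pyran-5-yl]-4-(4-methoxyphenyl)butane-1,3,4-trione F1. Without purification, this is warmed with piperidinium acetate in toluene, where intramolecular Knoevenagel condensation of the C6 methylene with the C7 aldehyde, loss of water and tautomerisation should give 22 directly. The route is rejoined at 22 and step 10 is skipped.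

2. Step 3. Acid liberated during the formylation may strip methanol from the acetal, with further formylation of the enol ether so formed, or the hindered trisubstituted enol ether may react sluggishly. The fallback sets out from 7 and uses a pyridine-buffered acylation in place of the chloroiminium electrophile. Trichloroacetyl chloride and pyridine in CH2Cl2 at 0 °C acylate C4a to give 2,2,2-trichloro-1-[2,2-dimethyl-6-(1,2,2-trimethoxyethyl)-3,4-dihydro-2H-pyran-5-yl]ethanone F2. NaOMe in MeOH cleaves the trichloromethyl ketone in the haloform manner to methyl 2,2-dimethyl-6-(1,2,2-trimethoxyethyl)-3,4-dihydro-2H-pyran-5-carboxylate F3. i-Bu2AlH in CH2Cl2 at −78 °C reduces the ester to [2,2-dimethyl-6-(1,2,2-trimethoxyethyl)-3,4-dihydro-2H-pyran-5-yl]methanol F4, and MnO2 in CH2Cl2 oxidises this allylic alcohol to aldehyde 9, where the route is rejoined.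

3. Step 11. Hydride abstraction at C4 may be slow because the aroylcarbonyl group deactivates the ring, and the hydroquinone monomethyl ether may instead be over-oxidised towards a quinone. The fallback sets out from 22 and replaces hydride abstraction by radical bromination and elimination on the protected phenol. Ac2O, Et3N and DMAP give 8-methoxy-6-[2-(4-methoxyphenyl)-2-oxoacetyl]-2,2-dimethylchroman-5-yl acetate F5. NBS with AIBN in PhCF3 at 80 °C brominates benzylic C4 to racemic 4-bromo-8-methoxy-6-[2-(4-methoxyphenyl)-2-oxoacetyl]-2,2-dimethylchroman-5-yl acetate F6. DBU in THF eliminates HBr to 8-methoxy-6-[2-(4-methoxyphenyl)-2-oxoacetyl]-2,2-dimethyl-2H-chromen-5-yl acetate F7, and K2CO3 in MeOH at 0 °C removes the acetate to give 23, where the route ends.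

**Further compounds**

F1 | step 9 | 1-[6-(1-methoxy-2-oxoethyl)-2,2-dimethyl-3,4-dihydro-2H-pyran-5-yl]-4-(4-methoxyphenyl)butane-1,3,4-trione (racemic) | COC(C=O)C1=C(C(=O)CC(=O)C(=O)c2ccc(OC)cc2)CCC(C)(C)O1
F2 | step 3 | 2,2,2-trichloro-1-[2,2-dimethyl-6-(1,2,2-trimethoxyethyl)-3,4-dihydro-2H-pyran-5-yl]ethanone (racemic) | COC(OC)C(OC)C1=C(C(=O)C(Cl)(Cl)Cl)CCC(C)(C)O1
F3 | step 3 | methyl 2,2-dimethyl-6-(1,2,2-trimethoxyethyl)-3,4-dihydro-2H-pyran-5-carboxylate (racemic) | COC(OC)C(OC)C1=C(C(=O)OC)CCC(C)(C)O1
F4 | step 3 | [2,2-dimethyl-6-(1,2,2-trimethoxyethyl)-3,4-dihydro-2H-pyran-5-yl]methanol (racemic) | COC(OC)C(OC)C1=C(CO)CCC(C)(C)O1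
F5 | step 11 | 8-methoxy-6-[2-(4-methoxyphenyl)-2-oxoacetyl]-2,2-dimethylchroman-5-yl acetate | COc1ccc(C(=O)C(=O)c2cc(OC)c3c(c2OC(C)=O)CCC(C)(C)O3)cc1
F6 | step 11 | 4-bromo-8-methoxy-6-[2-(4-methoxyphenyl)-2-oxoacetyl]-2,2-dimethylchroman-5-yl acetate (racemic) | COc1ccc(C(=O)C(=O)c2cc(OC)c3c(c2OC(C)=O)C(Br)CC(C)(C)O3)cc1
F7 | step 11 | 8-methoxy-6-[2-(4-methoxyphenyl)-2-oxoacetyl]-2,2-dimethyl-2H-chromen-5-yl acetate | COc1ccc(C(=O)C(=O)c2cc(OC)c3c(c2OC(C)=O)C=CC(C)(C)O3)cc1
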